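**Plan**
- Retrosynthesis: the C3'–Br bond of ring B is cut first (late bromination ortho to the phenol OH). Ring B is then opened across C1'–C6' and C3'–C4' to an aryloxyacetone and 2-bromomalonaldehyde. The O–CH2 bond leads back to 2,3,5-tribromo-6-methoxyphenol, whose OH derives from a formyl group.
- Enabling feature: in ring B, C1' (ether oxygen), C2' (OH) and C3' are the three carbons of an acetonyl ether, and C4', C5' (Br) and C6' are the three carbons of 2-bromomalonaldehyde. The crowded ring A oxygen is therefore only ever joined to an sp3 carbon.
- Forward order: ring A is bought as a benzene ring and decorated (dibromination, O-methylation, CHO to OH). The acetonyl chain is attached, ring B is closed by a double aldol condensation, and one bromination finishes the molecule.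
- Stereochemistry: the target has no stereocentre; the transient sp3 centres of the annulation disappear on aromatisation.

Key step: step 5

Remark: 2-bromo-6-hydroxybenzaldehyde, chloroacetone and 2-bromomalonaldehyde are taken as purchased materials. The bromosalicylaldehyde is used because its dibromination gives the ring A pattern directly, without a formylation of a deactivated tribromophenol.

**Step 1**
Reactants: 1 2-bromo-6-hydroxybenzaldehyde
Product: 3 2,3,5-tribromo-6-hydroxybenzaldehyde, via 2,3-dibromo-6-hydroxybenzaldehyde 2 (not isolated)
Conditions: Br2 (2.2 equiv), AcOH, rt to 50 °C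
Reagents that add atoms: bromine, BrBr
Why: Electrophilic aromatic bromination, as in the conversion of salicylaldehyde into its 3,5-dibromo derivative; the OH group activates only its para and ortho positions, while the remaining C–H is meta to OH and deactivated by the formyl and bromo groups.

**Step 2**
Reactants: 3 2,3,5-tribromo-6-hydroxybenzaldehyde
Product: 4 2,3,5-tribromo-6-methoxybenzaldehyde
Conditions: MeI, K2CO3, DMF, rt
Reagents that add atoms: iodomethane, CI
Why: Williamson O-methylation of an acidic, halogenated salicylaldehyde phenoxide by SN2 on iodomethane; the aldehyde and aryl bromides are inert to carbonate.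

**Step 3**
Reactants: 4 2,3,5-tribromo-6-methoxybenzaldehyde
Product: 6 2,3,5-tribromo-6-methoxyphenol, via 2,3,5-tribromo-6-methoxyphenyl formate 5 (not isolated)
Conditions: mCPBA, CH2Cl2, 0 °C to reflux; then HCl (cat.), MeOH, rt
Reagents that add atoms: 3-chloroperoxybenzoic acid, OOC(=O)c1cccc(Cl)c1
Why: Baeyer–Villiger (Dakin-type) oxidation of an ortho-methoxybenzaldehyde, in which the ortho-methoxy group should favour aryl over hydride migration in the Criegee adduct; the labile aryl formate is then cleaved by acid-catalysed methanolysis.

**Step 4**
Reactants: 6 2,3,5-tribromo-6-methoxyphenol; 7 chloroacetone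
Product: 8 1-(2,3,5-tribromo-6-methoxyphenoxy)propan-2-one
Conditions: K2CO3, DMF, 50 °C
Reagents that add atoms: none
Why: Williamson O-alkylation of the phenoxide with an α-chloroketone, a carbonyl-accelerated SN2 at an unhindered sp3 carbon, which tolerates the two ortho substituents flanking the oxygen.

**Step 5**
Reactants: 8 1-(2,3,5-tribromo-6-methoxyphenoxy)propan-2-one; 9 2-bromomalonaldehyde
Product: 12 4-bromo-2-(2,3,5-tribromo-6-methoxyphenoxy)phenol, via open-chain enal 10 (not isolated), via cyclic aldol 11 (not isolated)
Conditions: NaOH (3 equiv), EtOH–H2O, rt to 50 °C; then aq HCl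
Reagents that add atoms: none
Why: NaOH converts 9 into its sodium enolate and reversibly enolises 8; aldol condensation of the aryloxy-bearing methylene carbon (future C1') with one formyl group (C6') gives open-chain enal 10 after loss of water. The methyl carbon (C3') then adds as its enolate to the second formyl group (C4'), a 6-(enolendo)-exo-trig closure that forms ring B as cyclic aldol 11; E1cB dehydration and tautomerisation of the resulting cyclohexadienone deliver the phenol, whose OH is the former ketone oxygen. The closest known reaction type is the Hill–Prelog [3+3] phenol synthesis from ketones with two enolisable α-carbons and sodium nitromalonaldehyde, which gives 4-nitrophenols. No stereocentre remains in the product, the two sp3 centres of 11 being erased on aromatisation. The step needs each α-carbon of the ketone to engage a different formyl group; this is secured by ring size (only that pairing closes a six-membered ring) and by the symmetry of 9, so either order of bond formation gives the same regioisomer with the aryloxy group ortho and bromine para to OH. Aromatisation makes the otherwise reversible aldol sequence irreversible, and the bromine sits on an enolised sp2 carbon for most of the sequence, where it is not open to displacement.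

**Step 6**
Reactants: 12 4-bromo-2-(2,3,5-tribromo-6-methoxyphenoxy)phenol
Product: 13 2,4-dibromo-6-(2,3,5-tribromo-6-methoxyphenoxy)phenol
Conditions: Br2 (1.05 equiv), AcOH, rt
Reagents that add atoms: bromine, BrBr
Why: Electrophilic aromatic bromination directed by the free phenol OH to its only open ortho position (para is already brominated); ring A is deactivated by three bromines and its single C–H is flanked by two of them.

**Compound list**
1 | 2-bromo-6-hydroxybenzaldehyde | O=Cc1c(O)cccc1Br | starting material
2 | 2,3-dibromo-6-hydroxybenzaldehyde | O=Cc1c(O)ccc(Br)c1Br | intermediate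
3 | 2,3,5-tribromo-6-hydroxybenzaldehyde (3,5,6-tribromosalicylaldehyde) | O=Cc1c(O)c(Br)cc(Br)c1Br | intermediate
4 | 2,3,5-tribromo-6-methoxybenzaldehyde | COc1c(Br)cc(Br)c(Br)c1C=O | intermediate
5 | 2,3,5-tribromo-6-methoxyphenyl formate | COc1c(Br)cc(Br)c(Br)c1OC=O | intermediate
6 | 2,3,5-tribromo-6-methoxyphenol | COc1c(Br)cc(Br)c(Br)c1O | intermediate
7 | chloroacetone | CC(=O)CCl | starting material
8 | 1-(2,3,5-tribromo-6-methoxyphenoxy)propan-2-one | COc1c(Br)cc(Br)c(Br)c1OCC(C)=O | intermediate
9 | 2-bromomalonaldehyde | O=CC(Br)C=O | starting material
10 | 2-bromo-5-oxo-4-(2,3,5-tribromo-6-methoxyphenoxy)hex-3-enal (open-chain enal, present as its enolate; alkene geometry and CHBr centre undefined) | CC(=O)C(Oc1c(Br)c(Br)cc(Br)c1OC)=CC(Br)C=O | intermediate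
11 | 4-bromo-5-hydroxy-2-(2,3,5-tribromo-6-methoxyphenoxy)cyclohex-2-en-1-one (cyclic aldol, mixture of diastereomers) | O=C1CC(O)C(Br)C=C1Oc1c(Br)c(Br)cc(Br)c1OC | intermediate
12 | 4-bromo-2-(2,3,5-tribromo-6-methoxyphenoxy)phenol | COc1c(Br)cc(Br)c(Br)c1Oc1cc(Br)ccc1O | intermediate
13 | 2,4-dibromo-6-(2,3,5-tribromo-6-methoxyphenoxy)phenol | COc1c(Br)cc(Br)c(Br)c1Oc1cc(Br)cc(Br)c1O | target

**Summary**
Total step count: 6. Longest linear sequence: 6 steps (1 to 13).

**Steps most likely to fail**

Step 5. The sodium enolate of 9 is a much weaker electrophile than its nitro counterpart, so the first intermolecular aldol addition may be outrun by base-induced degradation of 9 and self-condensation of 8. The fallback sets out from phenol 6 and brings ring B in intact. SNAr of the phenoxide of 6 on 4-bromo-2-fluorobenzaldehyde (K2CO3, DMAc, 120 °C; fluoride ortho to the formyl group is displaced) should give 4-bromo-2-(2,3,5-tribromo-6-methoxyphenoxy)benzaldehyde F1. Baeyer–Villiger oxidation with mCPBA in CH2Cl2, aided by the ortho-aryloxy group, should then give 4-bromo-2-(2,3,5-tribromo-6-methoxyphenoxy)phenyl formate F2. Acid-catalysed methanolysis of F2 returns to the route at 12. The price is a forcing aryl–oxygen bond formation at the hindered ring A oxygen.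

Step 3. Hydride migration in the Criegee adduct may compete with migration of the electron-poor, doubly ortho-substituted aryl group, which would oxidise the aldehyde to the acid level instead of inserting oxygen. The fallback sets out from aldehyde 4 and replaces hydride by methyl as the competing migrating group.
- MeMgBr (THF, −78 °C) should add to 4 to give 1-(2,3,5-tribromo-6-methoxyphenyl)ethan-1-ol F3.
- Dess–Martin oxidation should give 1-(2,3,5-tribromo-6-methoxyphenyl)ethan-1-one F4.
- Baeyer–Villiger oxidation with CF3CO3H (from trifluoroacetic anhydride and urea–hydrogen peroxide, Na2HPO4, CH2Cl2), in which aryl migrates in preference to methyl, should give 2,3,5-tribromo-6-methoxyphenyl acetate F5.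
- Methanolysis of F5 (K2CO3, MeOH) rejoins the route at 6.

Step 4. SN2 attack by the weakly nucleophilic, doubly ortho-flanked phenoxide may be slow enough for base-induced self-condensation of chloroacetone to consume the electrophile. The fallback sets out from 6 and uses a non-enolisable electrophile. Alkylation with propargyl bromide (K2CO3, acetone, reflux) should give 1,2,5-tribromo-4-methoxy-3-(prop-2-yn-1-yloxy)benzene F6. Markovnikov hydration of the terminal alkyne (HgSO4 cat., dilute H2SO4, aqueous THF, 60 °C) then returns to the route at 8. Both ortho positions of ring A are occupied, so cyclisation onto the arene cannot interfere.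

**Further compounds**
F1 | step 5 | 4-bromo-2-(2,3,5-tribromo-6-methoxyphenoxy)benzaldehyde | COc1c(Br)cc(Br)c(Br)c1Oc1cc(Br)ccc1C=O
F2 | step 5 | 4-bromo-2-(2,3,5-tribromo-6-methoxyphenoxy)phenyl formate | COc1c(Br)cc(Br)c(Br)c1Oc1cc(Br)ccc1OC=O
F3 | step 3 | 1-(2,3,5-tribromo-6-methoxyphenyl)ethan-1-ol (racemic) | COc1c(Br)cc(Br)c(Br)c1C(C)O
F4 | step 3 | 1-(2,3,5-tribromo-6-methoxyphenyl)ethan-1-one | COc1c(Br)cc(Br)c(Br)c1C(C)=O
F5 | step 3 | 2,3,5-tribromo-6-methoxyphenyl acetate | COc1c(Br)cc(Br)c(Br)c1OC(C)=O
F6 | step 4 | 1,2,5-tribromo-4-methoxy-3-(prop-2-yn-1-yloxy)benzene | COc1c(Br)cc(Br)c(Br)c1OCC#C
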